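Numbering: carbocycle C5–C10, lactone C7–C11(=C13)–C12(=O)–O–C8. The γ-lactone cannot be closed by O-alkylation, because a carboxylate on C11 cannot reach the rear of C8 in a trans-fused ring. The C12(=O)–O unit is therefore stitched in from a peroxydicarbonate in one pot: the C8 enolate of the C9 ketone attacks a peroxide oxygen from the open α-face (O–C8 bond, carbonate on O8), then iodine–lithium exchange at the 1-iodovinyl group on C7 closes the ring by acyl substitution (C11–C12 bond). The step exploits the α-carbon C8 of the cyclohexanone and the neighbouring equatorial C7 substituent, which end as the trans ring fusion. The precursor is a C8=C9 silyl enol ether carrying the vinyl iodide.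

Key step: step 15

Remark on names: C5 carries C4(=C3H2)–C15, C6 the ester oxygen, C9 the hydroxyl, C10 the methyl C14 and the oxirane C1–C2; β is the face of the C10 methyl, α the opposite face.
Assumption: 2-[(4-methoxybenzyl)oxy]acetaldehyde (1) and bis(4-tert-butylcyclohexyl) peroxydicarbonate (22) are taken as catalogue compounds, like 2, 5, 8 and 15.

Step 1
Reactants: 1 2-[(4-methoxybenzyl)oxy]acetaldehyde; 2 pent-1-en-3-one
Product: 3 (S)-2-[(4-methoxybenzyl)oxy]-5-oxoheptanal
Conditions: (R)-α,α-diphenylprolinol TMS ether (10 mol%), catechol (20 mol%), CH2Cl2, 4 °C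
Reagents that add atoms: none
Why: Enamine-catalysed Michael addition of an α-alkoxy aldehyde to a vinyl ketone; the E-enamine should be attacked on the face away from the CPh2OTMS group, which with the (R)-catalyst is expected to give the (S) centre that becomes C6.

Step 2
Reactants: 3 (S)-2-[(4-methoxybenzyl)oxy]-5-oxoheptanal
Product: 4 (S)-4-[(4-methoxybenzyl)oxy]-2-methylcyclohex-2-en-1-one
Conditions: Bn2NH·TFA (20 mol%), toluene, 50 °C
Reagents that add atoms: none
Why: Amine-salt-catalysed intramolecular aldol condensation (Robinson-type ring closure); only the ethyl-ketone α-carbon can reach the aldehyde through a six-membered ring, and the mild conditions should leave the α-alkoxy centre intact.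

Step 3
Reactants: 5 2-bromoprop-2-en-1-ol
Product: 6 [(2-bromoallyl)oxy](tert-butyl)dimethylsilane
Conditions: TBSCl, imidazole, DMF, 0 °C to rt
Reagents that add atoms: tert-butyldimethylsilyl chloride, CC(C)(C)[Si](C)(C)Cl
Why: Standard silylation of a primary allylic alcohol.

Step 4
Reactants: 4 (S)-4-[(4-methoxybenzyl)oxy]-2-methylcyclohex-2-en-1-one; 6 [(2-bromoallyl)oxy](tert-butyl)dimethylsilane
Product: 7 C9=C10 trimethylsilyl enol ether with 5β-[3-(TBSO)prop-1-en-2-yl] and 6α-OPMB
Conditions: 6, t-BuLi (2 equiv), Et2O, −78 °C; CuI; then 4, TMSCl, THF, −78 to −30 °C; Et3N quench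
Reagents that add atoms: chlorotrimethylsilane, C[Si](C)(C)Cl
Why: Bromine–lithium exchange and TMSCl-accelerated organocopper conjugate addition; addition to a 4-alkoxycyclohexenone should occur anti to the γ-alkoxy group, setting C5 (β) and giving the regiodefined silyl enol ether.

Step 5
Reactants: 7 C9=C10 trimethylsilyl enol ether; 8 bromoethene
Product: 9 C9 ketone with 10β-methyl, 10α-vinyl, 5β-side chain and 6α-OPMB
Conditions: PdCl2[P(o-tol)3]2 (5 mol%), Bu3SnF (1.1 equiv), toluene, 90 °C, sealed tube
Reagents that add atoms: none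
Why: Palladium-catalysed α-alkenylation of a ketone enolate via the tin enolate formed from the silyl enol ether; the vinyl group should be delivered to C10 on the face opposite the adjacent C5 substituent, setting the quaternary centre (methyl β, vinyl α).

Step 6
Reactants: 9 C9 ketone with 10α-vinyl
Product: 11 C7=C8 enone with 6α-OPMB, via C8=C9 trimethylsilyl enol ether 10 (not isolated)
Conditions: LiHMDS, TMSCl, THF, −78 °C; then Pd(OAc)2 (1.05 equiv), MeCN, rt
Reagents that add atoms: none
Why: Saegusa–Ito oxidation; C10 is quaternary, so only C8 can be enolised and the enone forms regiospecifically.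

Step 7
Reactants: 11 C7=C8 enone with 6α-OPMB
Product: 12 6α-hydroxy enone
Conditions: DDQ, CH2Cl2/pH 7 buffer, 0 °C
Reagents that add atoms: none
Why: Oxidative cleavage of the PMB ether, which has served as the anti-directing group for C5.

Step 8
Reactants: 12 6α-hydroxy enone
Product: 13 C7=C8 ene-6,9-dione
Conditions: Dess–Martin periodinane, NaHCO3, CH2Cl2, 0 °C to rt
Reagents that add atoms: none
Why: Neutral alcohol oxidation, chosen so that the now enolisable C5 centre is not epimerised.

Step 9
Reactants: 13 C7=C8 ene-6,9-dione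
Product: 14 6β-hydroxy enone (C9 ketone)
Conditions: NaBH4, CeCl3·7H2O, MeOH, −78 °C
Reagents that add atoms: none
Why: Luche 1,2-reduction; C6 should react rather than C9, which is flanked by the quaternary C10, and hydride should enter from the α-face, opposite the C5 side chain and the β-methyl on C10, inverting C6 to the β-alcohol.

Step 10
Reactants: 15 chlorodimethylvinylsilane
Product: 17 (1-bromovinyl)chlorodimethylsilane, via chloro(1,2-dibromoethyl)dimethylsilane 16 (not isolated)
Conditions: Br2, CH2Cl2, −78 °C; then Et3N, 40 °C; distillation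
Reagents that add atoms: bromine, BrBr
Why: Bromine addition to the vinylsilane followed by dehydrobromination of the α-silyl C–H gives the α-bromovinylsilane.

Step 11
Reactants: 14 6β-hydroxy enone; 17 (1-bromovinyl)chlorodimethylsilane
Product: 18 6β-O-[(1-bromovinyl)dimethylsilyl] ether of 14
Conditions: imidazole, CH2Cl2, 0 °C
Reagents that add atoms: none
Why: O-Silylation of the allylic alcohol installs the radical tether on the β-face.

Step 12
Reactants: 18 6β-O-[(1-bromovinyl)dimethylsilyl] ether
Product: 19 C9 ketone with cis-fused 2,2-dimethyl-3-methylene-1-oxa-2-silacyclopentane (O on C6, C11 on C7, both β)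
Conditions: Bu3SnH (syringe pump), AIBN (cat.), benzene (0.01 M), 80 °C
Reagents that add atoms: none
Why: Silicon-tethered vinyl-radical cyclisation; the α-silylvinyl radical should add 5-exo-trig to the enone β-carbon C7, the cis-fused ring forces the new C7–C11 bond onto the face of the C6 oxygen (β), and the α-keto radical at C8 is reduced by the stannane.

Step 13
Reactants: 19 cis-fused oxasilolane ketone
Product: 20 7β-(1-iodovinyl)-6β-hydroxy C9 ketone
Conditions: NIS (1.3 equiv), 2,6-lutidine, HFIP, 0 °C; aq. NaHCO3/Na2S2O3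
Reagents that add atoms: N-iodosuccinimide, O=C1CCC(=O)N1I
Why: Ipso-iododesilylation of the alkenylsiloxane, which should be faster than iodonium chemistry at the other two alkenes; hydrolysis of the residual silyl group frees the C6 hydroxyl.

Step 14
Reactants: 20 7β-(1-iodovinyl)-6β-hydroxy ketone
Product: 21 6β-OTMS C8=C9 trimethylsilyl enol ether
Conditions: TMSOTf (2.5 equiv), Et3N (3 equiv), CH2Cl2, 0 °C
Reagents that add atoms: trimethylsilyl triflate, C[Si](C)(C)OS(=O)(=O)C(F)(F)F
Why: Soft enolisation and silylation; the ketone can only enolise towards C8, and the C6 hydroxyl is capped so that no ester competes in the next step.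

Step 15
Reactants: 21 6β-OTMS C8=C9 trimethylsilyl enol ether; 22 bis(4-tert-butylcyclohexyl) peroxydicarbonate
Product: 25 trans-fused α-methylene γ-lactone with C9 ketone and 6β-OH, via potassium C8=C9 enolate 23 (not isolated), via 8α-alkoxycarbonyloxy ketone 24 (not isolated)
Conditions: KOt-Bu (1.05 equiv), THF, −78 °C; 22 (1.1 equiv), −78 °C; then t-BuLi (2.2 equiv), THF/Et2O/pentane, −100 to −78 °C; 1 M HCl/THF work-up
Reagents that add atoms: none
Why: Potassium tert-butoxide cleaves the enol silyl ether to the C8=C9 enolate 23, whose α-carbon attacks an O–O oxygen of the peroxydicarbonate, forming the O–C8 bond and leaving an alkyl carbonate on O8 (24). Iodine–lithium exchange at −100 °C then gives the alkenyllithium, which attacks that carbonate carbonyl in a Parham-type anionic cyclisation (5-exo-trig acyl substitution with loss of alkoxide), forming C11–C12 and the α-methylene lactone. The closest known reaction types are the α-oxygenation of ketone enolates with peroxydicarbonates and halogen–lithium-exchange-initiated intramolecular acylation in the presence of a ketone. The only ring closed is the γ-lactone, and it is closed at the C–C(=O) bond, which is geometrically compatible with a trans ring fusion whereas O-alkylation at C8 by a C11 carboxylate is not. C8 is the only new stereocentre: the peroxide should approach the enolate from the α-face, anti to the C7 substituent and away from the syn-axial C10 methyl and C6 silyloxy groups, so that O8 ends trans to C11. The step needs exchange to outrun addition to, or proton transfer from, the C9 ketone; the very low temperature, the fast iodide exchange and the five-membered intramolecular trap are relied on for this.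

Step 16
Reactants: 25 lactone with C9 ketone and 6β-OH
Product: 26 6β-isobutyrate of 25
Conditions: (i-PrCO)2O, DMAP (0.1 equiv), pyridine, CH2Cl2, 0 °C
Reagents that add atoms: isobutyric anhydride, CC(C)C(=O)OC(=O)C(C)C
Why: DMAP-catalysed acylation of the only free hydroxyl; C9 is still a ketone, so no second alcohol competes, and the low temperature limits enolisation at C8.

Step 17
Reactants: 26 6β-isobutyrate C9 ketone
Product: 27 9α-alcohol
Conditions: (S)-2-methyl-CBS-oxazaborolidine (1.0 equiv), catecholborane (1.8 equiv), toluene, −78 to −40 °C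
Reagents that add atoms: none
Why: CBS reduction; with C10 as the large and C8 as the small flank the (S)-catalyst should deliver hydride to the β-face and give the axial 9α-alcohol cis to O8, and catecholborane should leave the α-methylene lactone and the isolated alkenes untouched.

Step 18
Reactants: 27 9α-alcohol
Product: 28 (1R)-1,2-epoxide with C15 OTBS
Conditions: VO(Oi-Pr)3 (2 mol%), chiral bis-hydroxamic acid ligand (4 mol%, enantiomer chosen for 1R), cumene hydroperoxide, toluene, rt
Reagents that add atoms: cumene hydroperoxide, CC(C)(OO)c1ccccc1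
Why: Vanadium-catalysed hydroxyl-directed asymmetric epoxidation of a homoallylic alcohol; the C9 hydroxyl directs the oxidant to the C10 vinyl group only, and the chiral ligand is relied on to set C1.

Step 19
Reactants: 28 (1R)-1,2-epoxide with C15 OTBS
Product: 29 C15 allylic alcohol
Conditions: TBAF/AcOH (1:1), THF, 0 °C to rt
Reagents that add atoms: none
Why: Buffered fluoride desilylation of the primary allylic TBS ether, mild enough for the epoxide, the lactone and the ester.

Step 20
Reactants: 29 C15 allylic alcohol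
Product: 30 target (CNP0496100.1)
Conditions: activated MnO2, CH2Cl2, rt
Reagents that add atoms: none
Why: Manganese dioxide oxidises the primary allylic alcohol to the 2-substituted acrolein and should leave the non-allylic C9 hydroxyl untouched.

Compound list
1 | 2-[(4-methoxybenzyl)oxy]acetaldehyde | O=CCOCc1ccc(OC)cc1 | starting material
2 | pent-1-en-3-one | C=CC(=O)CC | starting material
3 | (S)-2-[(4-methoxybenzyl)oxy]-5-oxoheptanal | CCC(=O)CC[C@H](OCc1ccc(OC)cc1)C=O | intermediate
4 | (S)-4-[(4-methoxybenzyl)oxy]-2-methylcyclohex-2-en-1-one | O=C1CC[C@H](OCc2ccc(OC)cc2)C=C1C | intermediate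
5 | 2-bromoprop-2-en-1-ol | OCC(Br)=C | starting material
6 | [(2-bromoallyl)oxy](tert-butyl)dimethylsilane | C=C(Br)CO[Si](C)(C)C(C)(C)C | intermediate
7 | C9=C10 TMS enol ether, 5β-[3-(TBSO)prop-1-en-2-yl], 6α-OPMB | C[Si](C)(C)OC1=C(C)[C@H](C(=C)CO[Si](C)(C)C(C)(C)C)[C@@H](OCc2ccc(OC)cc2)CC1 | intermediate
8 | bromoethene | C=CBr | starting material
9 | C9 ketone, 10β-methyl, 10α-vinyl, 5β-side chain, 6α-OPMB | O=C1CC[C@H](OCc2ccc(OC)cc2)[C@@H](C(=C)CO[Si](C)(C)C(C)(C)C)[C@]1(C)C=C | intermediate
10 | C8=C9 TMS enol ether of 9 | C[Si](C)(C)OC1=CC[C@H](OCc2ccc(OC)cc2)[C@@H](C(=C)CO[Si](C)(C)C(C)(C)C)[C@]1(C)C=C | intermediate (not isolated)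
11 | C7=C8 enone, 6α-OPMB | O=C1C=C[C@H](OCc2ccc(OC)cc2)[C@@H](C(=C)CO[Si](C)(C)C(C)(C)C)[C@]1(C)C=C | intermediate
12 | 6α-hydroxy enone | O=C1C=C[C@H](O)[C@@H](C(=C)CO[Si](C)(C)C(C)(C)C)[C@]1(C)C=C | intermediate
13 | C7=C8 ene-6,9-dione | O=C1C=CC(=O)[C@@H](C(=C)CO[Si](C)(C)C(C)(C)C)[C@]1(C)C=C | intermediate
14 | 6β-hydroxy enone | O=C1C=C[C@@H](O)[C@@H](C(=C)CO[Si](C)(C)C(C)(C)C)[C@]1(C)C=C | intermediate
15 | chlorodimethylvinylsilane | C=C[Si](C)(C)Cl | starting material
16 | chloro(1,2-dibromoethyl)dimethylsilane | BrCC(Br)[Si](C)(C)Cl | intermediate (not isolated)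
17 | (1-bromovinyl)chlorodimethylsilane | C=C(Br)[Si](C)(C)Cl | intermediate
18 | 6β-O-[(1-bromovinyl)dimethylsilyl] ether of 14 | O=C1C=C[C@@H](O[Si](C)(C)C(Br)=C)[C@@H](C(=C)CO[Si](C)(C)C(C)(C)C)[C@]1(C)C=C | intermediate
19 | C9 ketone with cis-fused oxasilolane (O–C6, C11–C7, both β) | O=C1C[C@H]2C(=C)[Si](C)(C)O[C@H]2[C@@H](C(=C)CO[Si](C)(C)C(C)(C)C)[C@]1(C)C=C | intermediate
20 | 7β-(1-iodovinyl)-6β-hydroxy C9 ketone | O=C1C[C@@H](C(I)=C)[C@@H](O)[C@@H](C(=C)CO[Si](C)(C)C(C)(C)C)[C@]1(C)C=C | intermediate
21 | 6β-OTMS C8=C9 TMS enol ether | C[Si](C)(C)OC1=C[C@@H](C(I)=C)[C@@H](O[Si](C)(C)C)[C@@H](C(=C)CO[Si](C)(C)C(C)(C)C)[C@]1(C)C=C | intermediate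
22 | bis(4-tert-butylcyclohexyl) peroxydicarbonate | CC(C)(C)C1CCC(CC1)OC(=O)OOC(=O)OC1CCC(CC1)C(C)(C)C | starting material
23 | potassium C8=C9 enolate of 21 | [K]OC1=C[C@@H](C(I)=C)[C@@H](O[Si](C)(C)C)[C@@H](C(=C)CO[Si](C)(C)C(C)(C)C)[C@]1(C)C=C | intermediate (not isolated)
24 | 8α-[(4-tert-butylcyclohexyloxy)carbonyloxy] C9 ketone | O=C1[C@H](OC(=O)OC2CCC(CC2)C(C)(C)C)[C@@H](C(I)=C)[C@@H](O[Si](C)(C)C)[C@@H](C(=C)CO[Si](C)(C)C(C)(C)C)[C@]1(C)C=C | intermediate (not isolated)
25 | trans-fused α-methylene γ-lactone (O8 α, C11 β), C9 ketone, 6β-OH | O=C1[C@@H]2OC(=O)C(=C)[C@H]2[C@@H](O)[C@@H](C(=C)CO[Si](C)(C)C(C)(C)C)[C@]1(C)C=C | intermediate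
26 | 6β-isobutyrate of 25 | O=C1[C@@H]2OC(=O)C(=C)[C@H]2[C@@H](OC(=O)C(C)C)[C@@H](C(=C)CO[Si](C)(C)C(C)(C)C)[C@]1(C)C=C | intermediate
27 | 9α-alcohol | O[C@@H]1[C@@H]2OC(=O)C(=C)[C@H]2[C@@H](OC(=O)C(C)C)[C@@H](C(=C)CO[Si](C)(C)C(C)(C)C)[C@]1(C)C=C | intermediate
28 | (1R)-1,2-epoxide, C15 OTBS | O[C@@H]1[C@@H]2OC(=O)C(=C)[C@H]2[C@@H](OC(=O)C(C)C)[C@@H](C(=C)CO[Si](C)(C)C(C)(C)C)[C@]1(C)[C@@H]1CO1 | intermediate
29 | C15 allylic alcohol | O[C@@H]1[C@@H]2OC(=O)C(=C)[C@H]2[C@@H](OC(=O)C(C)C)[C@@H](C(=C)CO)[C@]1(C)[C@@H]1CO1 | intermediate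
30 | CNP0496100.1 | C=C1C(=O)O[C@@H]2[C@@H]1[C@@H](OC(=O)C(C)C)[C@@H](C(=C)C=O)[C@](C)([C@@H]1CO1)[C@@H]2O | target

Total step count: 20. Longest linear sequence: 18 steps (steps 1, 2, 4–9, 11–20).

Steps most likely to fail

Step 15. The alkyllithium or the new alkenyllithium may add to the C9 ketone, or the α-carbonyloxy ketone may be enolised so that the carbonate migrates to O9; the enolate oxygenation itself may also stall. The fallback sets out from 21: potassium tert-butoxide followed by 2-(phenylsulfonyl)-3-phenyloxaziridine should give the 8α-hydroxy ketone F1. Palladium-catalysed carbonylative lactonisation (Pd(PPh3)4, CO 1 atm, Et3N, DMF, 60 °C) then closes the lactone from the existing O8 onto the acyl-palladium, and dilute HCl work-up returns to 25.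

Step 17. Substrate-controlled axial delivery of hydride from the α-face may override the catalyst and give poor facial selectivity, or the α-methylene lactone may be reduced. The fallback sets C9 before the Michael acceptor exists. It sets out from 20: isobutyrylation gives the ester ketone F2; KHMDS and the same oxaziridine give the 8α-hydroxy ketone F3; L-Selectride (THF, −78 °C, equatorial attack) gives the 8α,9α-diol F4; carbonylative lactonisation as above, in which only O8 can reach the acyl-palladium, returns to 27.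

Step 5. Reductive elimination at the hindered tetrasubstituted enolate carbon may be slow, so that protodesilylation to the simple ketone or O-alkenylation takes over. The fallback sets out from 7: MeLi (THF, 0 °C) gives the lithium enolate, and Michael addition to phenyl vinyl sulfoxide, anti to the C5 side chain, gives the sulfoxide F5; thermal syn-elimination (toluene, 110 °C, CaCO3) returns to 9.

Further compounds
F1 | step 15 | 8α-hydroxy C9 ketone with 6β-OTMS and 7β-(1-iodovinyl) | O=C1[C@H](O)[C@@H](C(I)=C)[C@@H](O[Si](C)(C)C)[C@@H](C(=C)CO[Si](C)(C)C(C)(C)C)[C@]1(C)C=C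
F2 | step 17 | 6β-isobutyrate of 20 | O=C1C[C@@H](C(I)=C)[C@@H](OC(=O)C(C)C)[C@@H](C(=C)CO[Si](C)(C)C(C)(C)C)[C@]1(C)C=C
F3 | step 17 | 8α-hydroxy C9 ketone with 6β-isobutyrate | O=C1[C@H](O)[C@@H](C(I)=C)[C@@H](OC(=O)C(C)C)[C@@H](C(=C)CO[Si](C)(C)C(C)(C)C)[C@]1(C)C=C
F4 | step 17 | 8α,9α-diol with 6β-isobutyrate and 7β-(1-iodovinyl) | O[C@@H]1[C@H](O)[C@@H](C(I)=C)[C@@H](OC(=O)C(C)C)[C@@H](C(=C)CO[Si](C)(C)C(C)(C)C)[C@]1(C)C=C
F5 | step 5 | 10α-[2-(phenylsulfinyl)ethyl] C9 ketone | O=C1CC[C@H](OCc2ccc(OC)cc2)[C@@H](C(=C)CO[Si](C)(C)C(C)(C)C)[C@]1(C)CCS(=O)c1ccccc1
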